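**Plan**
- Retrosynthesis: cut the ester C(=O)–O bond first (acyl part = 3-(4-hydroxyphenyl)propanoic acid, alcohol part = pentacosan-1-ol), then the C9–C10 bond of the pentacosyl chain (C1 = OCH2). This gives a C16 unit and a C9–OH unit, each traced back to a carboxylic acid one carbon longer.
- Enabling feature: C2–C25 of the alcohol chain is an unbranched run of CH2 groups, and C9 and C10 are plain methylenes flanked by methylenes, with the only chain heteroatom (the O on C1) eight carbons away. Both ends are therefore unstabilised primary alkyl radicals that can be made by anodic decarboxylation and simply combine. The only ring (the para-hydroxyphenyl ring) and its oxidisable phenol are kept out of the cell by attaching the acyl part afterwards.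
- Forward: step 1, crossed Kolbe electrolysis of heptadecanoic acid with 10-hydroxydecanoic acid, joins the chain to pentacosan-1-ol. Step 2, acid-catalysed esterification with 3-(4-hydroxyphenyl)propanoic acid, needs no protecting group.
- Stereochemistry (remark): the target has no stereocentre and no stereogenic double bond, so it is achiral and nothing has to be set or preserved.

Key step: step 1

**Step 1**
Reactants: 1 heptadecanoic acid (3 equiv); 2 10-hydroxydecanoic acid (1 equiv)
Product: 5 pentacosan-1-ol, via hexadecyl radical 3 (not isolated), via 9-hydroxynonyl radical 4 (not isolated)
Conditions: Pt anode/Pt cathode, undivided cell, KOH (ca. 0.1 equiv per CO2H), MeOH under a layer of light petroleum, 45–50 °C, constant current ca. 0.2 A cm−2 with periodic polarity reversal, until just alkaline; aq. KOH wash, silica chromatography, recrystallisation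
Reagents that add atoms: none
Why: Mixed (crossed) Kolbe electrolysis: at the carboxylate-covered platinum anode at high current density each carboxylate is oxidised by one electron to an acyloxy radical that loses CO2 at once, giving the primary radicals 3 and 4 in high local concentration at the electrode, where they combine to form the C9–C10 bond of the chain while protons are reduced to H2 at the cathode. The closest known reaction type is the crossed Kolbe coupling of a fatty acid with an ω-functionalised alkanoic acid, long used to build long-chain lipids and pheromones. No ring is closed and no stereocentre is formed. The step needs the one-electron (radical) path and not the two-electron path to carbocations: both radicals are unbranched, primary and carry no α-heteroatom or aryl group (the oxygen of 4 is separated from the radical carbon by eight CH2 groups), so further oxidation is unfavourable, and weakly acidic methanol on smooth platinum favours dimerisation. It also needs the primary hydroxyl to survive, which should hold because the anode surface is blocked by carboxylate at the Kolbe potential and the solvent methanol, itself a primary alcohol, is left untouched under the same conditions. Cross- against homo-coupling is statistical, so the cheaper acid 1 is used in threefold excess to draw 2 mainly into 5, and the symmetric by-products dotriacontane (no OH) and octadecane-1,18-diol (two OH) should separate cleanly from the mono-alcohol on silica or by crystallisation.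

**Step 2**
Reactants: 5 pentacosan-1-ol; 6 3-(4-hydroxyphenyl)propanoic acid (1.5 equiv)
Product: 7 pentacosyl 3-(4-hydroxyphenyl)propanoate
Conditions: p-TsOH·H2O (5 mol%), toluene, reflux, Dean–Stark trap; aq. NaHCO3 wash, recrystallisation
Reagents that add atoms: none
Why: Fischer esterification driven by azeotropic removal of water; the primary aliphatic alcohol is far more nucleophilic than the phenolic OH and aryl esters are disfavoured at equilibrium, so the carboxyl group should be esterified by 5 selectively without phenol protection, and the excess of 6 is removed by the bicarbonate wash.

**Compound list**
1 | heptadecanoic acid | CCCCCCCCCCCCCCCCC(=O)O | starting material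
2 | 10-hydroxydecanoic acid | OCCCCCCCCCC(=O)O | starting material
3 | hexadecyl radical | CCCCCCCCCCCCCCC[CH2] | intermediate
4 | 9-hydroxynonyl radical | [CH2]CCCCCCCCO | intermediate
5 | pentacosan-1-ol | CCCCCCCCCCCCCCCCCCCCCCCCCO | intermediate
6 | 3-(4-hydroxyphenyl)propanoic acid | OC(=O)CCc1ccc(O)cc1 | starting material
7 | pentacosyl 3-(4-hydroxyphenyl)propanoate | CCCCCCCCCCCCCCCCCCCCCCCCCOC(=O)CCc1ccc(O)cc1 | target

**Total step count:** 2
**Longest linear sequence:** 2 steps

**Steps most likely to fail** (the route has only two steps, so both are given, the riskier first)

1. Step 1. What may go wrong: homo-coupling may consume most of the hydroxy acid. A film of waxy product may passivate the anode, so that the potential rises and the two-electron path to carbocation products (methyl ethers, alkenes) takes over. The free primary hydroxyl may be oxidised at the anode. Fallback (polar organometallic coupling at the same bond in place of the anodic radical coupling): this fallback does not use 1 or 2. It sets out from commercial 9-bromononan-1-ol and 1-bromohexadecane and comes back to the route at 5. 9-Bromononan-1-ol is protected with 3,4-dihydro-2H-pyran and PPTS in CH2Cl2 to give 2-[(9-bromononyl)oxy]oxane F1 (racemic at the acetal carbon, which is later removed). 1-Bromohexadecane and magnesium in THF give hexadecylmagnesium bromide F2. Copper-catalysed Grignard–alkyl bromide coupling of F1 with F2 (Li2CuCl4, 2–3 mol%, THF, −10 °C to rt) should give 2-(pentacosyloxy)oxane F3. Methanolysis of the acetal (p-TsOH cat., MeOH–THF, 40 °C) should give 5.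

2. Step 2. What may go wrong: conversion of the sparingly soluble waxy alcohol may stay incomplete. The phenolic hydroxyl may be acylated in competition, giving oligoesters. The alcohol may undergo acid-catalysed etherification at reflux. Fallback (protecting-group route with carbodiimide activation in place of equilibrium esterification): it sets out from 5 and comes back to the route at 7. Steglich esterification of 5 with commercial 3-[4-(benzyloxy)phenyl]propanoic acid (EDC·HCl, DMAP cat., CH2Cl2–THF, rt) should give pentacosyl 3-[4-(benzyloxy)phenyl]propanoate F4. Hydrogenolysis of the benzyl ether (H2 1 atm, 10% Pd/C, EtOAc–THF, rt to 40 °C) should give 7, the alkyl ester being inert to these conditions.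

**Further compounds**
F1 | step 1 | 2-[(9-bromononyl)oxy]oxane | BrCCCCCCCCCOC1CCCCO1
F2 | step 1 | hexadecylmagnesium bromide | CCCCCCCCCCCCCCCC[Mg]Br
F3 | step 1 | 2-(pentacosyloxy)oxane | CCCCCCCCCCCCCCCCCCCCCCCCCOC1CCCCO1
F4 | step 2 | pentacosyl 3-[4-(benzyloxy)phenyl]propanoate | CCCCCCCCCCCCCCCCCCCCCCCCCOC(=O)CCc1ccc(OCc2ccccc2)cc1
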